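**Plan**

1. Numbering (kept for all intermediates): lactone C2(CH3)–C3(=O)–O–C4–C5–C6; 14-membered carbocycle C4–C5–C6–C7…C17; epoxide C9–C10; OOH on C13; C14=C15; C17 = C(CH3)OH. The lactone ties the C4 oxygen to C6 (1,3 on the carbocycle) through C3 and C2, so a bromoacetal on O4 holds a C2 radical six atoms from C6 of a C6=C7 ring alkene.
2. Cuts, in retrosynthetic order: C13–OOH (ene reaction on C13=C14); C3=O back to an ethyl acetal; C2–C6 (radical closure); acetal C3–O4; C6=C7 (ring-closing metathesis); C5–C6 and C7–C8 (two vinyl units). What remains is (2E,6E)-farnesol, which supplies C8–C17, C4, C5 and the three ring methyl groups.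
3. Forward order: farnesol head (C17=C4) to epoxide, triol and 4,5-epoxide; tail methyl C8 to allylic alcohol, 9,10-epoxide and triflate; both vinyl groups in one operation; 14-membered ring; bromoacetal; tetrahydropyran ring; lactone; hydroperoxide.
4. Stereochemistry: C4 and C17 from a D-tartrate Sharpless epoxidation with inversion at C17 on hydrolysis; C9 and C10 from an L-tartrate Sharpless epoxidation; C6 from the chair transition state of the radical closure, relative to C4; C2 by base equilibration; C13 from the face on which singlet oxygen meets the macrocycle.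

Key step: step 11

Remark: dilute-acid hydrolysis of the 3,3-disubstituted 2,3-epoxy alcohol 2 is taken to occur at the tertiary carbon with inversion, as is usual for this class.
Remark: the C6=C7 alkene from ring closure is carried on as its E/Z mixture (drawn E), and commercial ethyl 1-propenyl ether is used as its isomer mixture; both alkenes end as sp3 carbons.

**Route**

Step 1
Reactants: 1 (2E,6E)-farnesol
Product: 2 (2R,3R)-2,3-epoxyfarnesol (4R,17R-epoxide, C5 carbinol)
Conditions: Ti(OiPr)4 (cat.), D-(−)-diethyl tartrate (cat.), t-BuOOH, 4 Å MS, CH2Cl2, −20 °C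
Reagents that add atoms: tert-butyl hydroperoxide, CC(C)(C)OO
Why: Sharpless asymmetric epoxidation touches only the allylic alcohol alkene, and the D-(−)-tartrate delivers oxygen to the face that gives the 4R,17R epoxide while the two remote trisubstituted alkenes stay intact.

Step 2
Reactants: 2 (2R,3R)-2,3-epoxyfarnesol
Product: 3 (2R,3S,6E)-3,7,11-trimethyldodeca-6,10-diene-1,2,3-triol (4R,17S)
Conditions: HClO4 (cat.), THF/H2O, 0 °C
Reagents that add atoms: water, O
Why: Acid-catalysed epoxide hydrolysis opens the protonated oxirane at the tertiary carbon C17 with inversion (17R to 17S) and leaves the C4–O bond, hence 4R, untouched; cold dilute acid does not hydrate the isolated alkenes.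

Step 3
Reactants: 3 (2R,3S)-triol
Product: 5 (2S,5E)-6,10-dimethyl-2-[(2R)-oxiran-2-yl]undeca-5,9-dien-2-ol (4R-4,5-epoxide, free 17S-OH), via primary tosylate 4 (not isolated)
Conditions: TsCl, Et3N, Bu2SnO (cat.), CH2Cl2, 0 °C; then K2CO3, MeOH, 0 °C
Reagents that add atoms: none
Why: Stannylene-catalysed sulfonylation selects the primary C5 hydroxyl and the C4 oxygen then closes the oxirane by 3-exo-tet displacement at C5, so C4 and C17 keep their configuration, the weak base and low temperature holding back Payne rearrangement by the tertiary alkoxide.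

Step 4
Reactants: 5 epoxy alcohol
Product: 6 triethylsilyl ether of 5 (17S-OSiEt3, 4R-oxirane)
Conditions: Et3SiOTf, 2,6-lutidine, CH2Cl2, −78 °C
Reagents that add atoms: triethylsilyl trifluoromethanesulfonate, CC[Si](CC)(CC)OS(=O)(=O)C(F)(F)F
Why: Silyl triflate with a hindered pyridine base silylates a tertiary alcohol at −78 °C without opening the neighbouring oxirane, and the ether keeps the C17 oxygen out of Payne rearrangement, acetal exchange and capture of the lactol carbon in later steps.

Step 5
Reactants: 6 silyl ether
Product: 7 (2E,6E,10S)-2,6-dimethyl-10-[(2R)-oxiran-2-yl]-10-(triethylsilyloxy)undeca-2,6-dien-1-ol (C8 allylic alcohol, 9E)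
Conditions: SeO2 (cat.), t-BuOOH, salicylic acid (cat.), CH2Cl2, 0 °C to rt, stopped at partial conversion
Reagents that add atoms: tert-butyl hydroperoxide, CC(C)(C)OO
Why: SeO2-catalysed allylic oxidation (ene reaction, then [2,3]-shift) prefers the terminal, most electron-rich trisubstituted alkene and oxidises its E-methyl group, giving the (E)-2-methyl allylic alcohol needed for the second directed epoxidation.

Step 6
Reactants: 7 allylic alcohol
Product: 8 bis-epoxy alcohol, [(2S,3S)-3-{(3E,7S)-3-methyl-7-[(2R)-oxiran-2-yl]-7-(triethylsilyloxy)oct-3-en-1-yl}-2-methyloxiran-2-yl]methanol (9S,10S-epoxide)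
Conditions: Ti(OiPr)4 (cat.), L-(+)-diethyl tartrate (cat.), t-BuOOH, 4 Å MS, CH2Cl2, −20 °C
Reagents that add atoms: tert-butyl hydroperoxide, CC(C)(C)OO
Why: A second Sharpless asymmetric epoxidation, now with the L-(+)-tartrate, epoxidises only the new allylic alcohol and sets 9S,10S under reagent control, the isolated C13=C14 alkene being inert to the titanium system.

Step 7
Reactants: 8 bis-epoxy alcohol
Product: 9 C8 trifluoromethanesulfonate of 8
Conditions: Tf2O, 2,6-lutidine, CH2Cl2, −78 °C; cold aqueous work-up, used at once
Reagents that add atoms: trifluoromethanesulfonic anhydride, O=S(=O)(OS(=O)(=O)C(F)(F)F)C(F)(F)F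
Why: Triflation of the primary hydroxyl of a 2,3-epoxy alcohol at −78 °C is standard and gives the most reactive leaving group for the hindered C8 position.

Step 8
Reactants: 9 epoxy triflate
Product: 10 open-chain diene alcohol (C6 and C7 vinyl termini; 4R-OH; 17S-OSiEt3; 9S,10S-epoxide; 13E)
Conditions: CH2=CHMgBr (excess), CuBr·SMe2 (cat.), THF, −78 to −20 °C, quenched cold
Reagents that add atoms: vinylmagnesium bromide, C=C[Mg]Br
Why: Copper-catalysed Grignard chemistry forms both C–C bonds, by SN2 displacement of the primary triflate at C8 and by opening of the monosubstituted oxirane at its CH2 terminus C5, while the trisubstituted 9,10-epoxide is too hindered to react at low temperature and no stereocentre is touched.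

Step 9
Reactants: 10 diene alcohol
Product: 11 macrocyclic alkenol, (4R,9S,10S,13E,17S)-9,10-epoxy-9,13,17-trimethyl-17-(triethylsilyloxy)cyclotetradeca-6,13-dien-4-ol (target numbering)
Conditions: RuCl2(PCy3)2(=CHPh) (first-generation Grubbs catalyst, 10 mol %), CH2Cl2 (1 mM), 40 °C
Reagents that add atoms: none
Why: Ring-closing metathesis of the two monosubstituted alkenes with the first-generation catalyst, which does not engage the trisubstituted C13=C14 alkene, closes the 14-membered ring at high dilution.

Step 10
Reactants: 11 macrocyclic alkenol; 12 ethyl 1-propenyl ether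
Product: 13 bromoacetal, O4–CH(OEt)–CHBr–CH3 on the C6=C7 macrocycle (acetal and C–Br carbons mixed)
Conditions: 12 (5 equiv), NBS (2 equiv), 2,6-lutidine (0.2 equiv), CH2Cl2, −40 to 0 °C
Reagents that add atoms: N-bromosuccinimide, O=C1CCC(=O)N1Br
Why: In this bromoacetalisation NBS brominates the electron-rich enol ether far faster than the ring alkenes and the resulting oxocarbenium ion is captured by the only free hydroxyl, the one on C4.

Step 11
Reactants: 13 bromoacetal
Product: 14 bicyclic ethyl acetal (6R; C2 and C3 mixed; 2-ethoxytetrahydropyran fused across C4 and C6 of the carbocycle)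
Conditions: Bu3SnH (syringe pump), AIBN (cat.), benzene (2 mM), 80 °C
Reagents that add atoms: none
Why: Bu3Sn• takes the bromine atom of 13 and the secondary C2 radical adds to C6, the nearer carbon of the C6=C7 ring alkene, after which the C7 radical is reduced by Bu3SnH to the ring CH2; this is the Ueno–Stork bromoacetal cyclisation in its homoallylic, six-ring form. The ring closed is the 2-ethoxytetrahydropyran C2–C3–O–C4–C5–C6, by 6-exo-trig attack, and the new skeletal bond is C2–C6. C6 is set by the chair-like transition state in which the C4–C17 and C6–C7 bonds, the two arms of the 14-membered ring, are both equatorial, so H6 ends cis to H4 (6R); C2 forms as a mixture and, like the acetal carbon C3, is converged in steps 13 and 14. The step needs ring closure to outrun direct reduction of the C2 radical and 1,5-hydrogen transfer from allylic C5, which slow addition of Bu3SnH at high dilution and the acetal tether (no ester rotamer penalty) secure; 7-endo attack at C7 is the slower mode. The C7 radical is separated from the epoxide carbon C9 by C8 and so cannot open the oxirane, and the C13=C14 alkene is out of reach.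

Step 12
Reactants: 14 bicyclic ethyl acetal
Product: 15 lactol (C3–OH; C2 and C3 mixed)
Conditions: pyridinium p-toluenesulfonate (cat.), acetone/H2O (4:1), 40 °C
Reagents that add atoms: water, O
Why: Acid-catalysed hydrolysis of a 2-alkoxytetrahydropyran proceeds under conditions that trisubstituted epoxides and tertiary triethylsilyl ethers normally survive, and the silyl ether stops the C17 oxygen from trapping the oxocarbenium ion as a bicyclic acetal.

Step 13
Reactants: 15 lactol
Product: 16 δ-lactone (C2 epimers)
Conditions: Pr4N[RuO4] (cat.), N-methylmorpholine N-oxide, 4 Å MS, CH2Cl2, rt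
Reagents that add atoms: none
Why: Ley–Griffith oxidation turns the lactol into the lactone under neutral conditions that leave the epoxide, the alkene and the silyl ether alone.

Step 14
Reactants: 16 lactone (C2 epimers)
Product: 17 (2S)-lactone silyl ether (2S,4R,6R,9S,10S,13E,17S)
Conditions: DBU, toluene, rt
Reagents that add atoms: none
Why: Base-mediated epimerisation through the lactone enolate moves the C2 methyl group into the equatorial position, trans to the equatorial C6–C7 bond, which is the 2S configuration.

Step 15
Reactants: 17 (2S)-lactone silyl ether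
Product: 18 hydroxy lactone (free 17S-OH)
Conditions: Bu4NF, AcOH, THF, 0 °C to rt
Reagents that add atoms: none
Why: Fluoride cleaves the tertiary triethylsilyl ether, and the acetic acid buffer protects the lactone and the epoxide from the basic medium.

Step 16
Reactants: 18 hydroxy lactone
Product: 19 target hydroperoxide CNP0297487.4
Conditions: O2, visible light, tetraphenylporphyrin (cat.), CH2Cl2, 0 °C
Reagents that add atoms: dioxygen, O=O
Why: In the Schenck ene reaction singlet oxygen bonds to C13 of the only alkene, takes an allylic hydrogen from C15 on the more crowded side of the double bond (cis effect) and leaves the new C14=C15 alkene E, the face being chosen by the macrocycle conformation, so that the regioisomer from hydrogen abstraction at the C13 methyl group and any 13R epimer have to be separated from the required 13S product.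

**Compound list**

1 | (2E,6E)-farnesol | CC(C)=CCC/C(C)=C/CC/C(C)=C/CO | starting material
2 | (2R,3R)-2,3-epoxyfarnesol | CC(C)=CCC/C(C)=C/CC[C@@]1(C)O[C@@H]1CO | intermediate
3 | (2R,3S,6E)-3,7,11-trimethyldodeca-6,10-diene-1,2,3-triol | CC(C)=CCC/C(C)=C/CC[C@](C)(O)[C@H](O)CO | intermediate
4 | 1-O-tosylate of triol 3 (not isolated) | CC(C)=CCC/C(C)=C/CC[C@](C)(O)[C@H](O)COS(=O)(=O)c1ccc(C)cc1 | intermediate
5 | (2S,5E)-6,10-dimethyl-2-[(2R)-oxiran-2-yl]undeca-5,9-dien-2-ol | CC(C)=CCC/C(C)=C/CC[C@](C)(O)[C@H]1CO1 | intermediate
6 | triethylsilyl ether of 5 | CC(C)=CCC/C(C)=C/CC[C@](C)(O[Si](CC)(CC)CC)[C@H]1CO1 | intermediate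
7 | (2E,6E,10S)-2,6-dimethyl-10-[(2R)-oxiran-2-yl]-10-(triethylsilyloxy)undeca-2,6-dien-1-ol | OC/C(C)=C/CC/C(C)=C/CC[C@](C)(O[Si](CC)(CC)CC)[C@H]1CO1 | intermediate
8 | (9S,10S)-epoxy alcohol of 7 (bis-epoxide) | OC[C@]1(C)O[C@H]1CC/C(C)=C/CC[C@](C)(O[Si](CC)(CC)CC)[C@H]2CO2 | intermediate
9 | C8 triflate of 8 | FC(F)(F)S(=O)(=O)OC[C@]1(C)O[C@H]1CC/C(C)=C/CC[C@](C)(O[Si](CC)(CC)CC)[C@H]2CO2 | intermediate
10 | open-chain diene alcohol (4R,9S,10S,13E,17S) | C=CC[C@]1(C)O[C@H]1CC/C(C)=C/CC[C@](C)(O[Si](CC)(CC)CC)[C@H](O)CC=C | intermediate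
11 | macrocyclic C6=C7 alkenol (4R,9S,10S,13E,17S) | O[C@@H]1C/C=C/C[C@]2(C)O[C@H]2CC/C(C)=C/CC[C@]1(C)O[Si](CC)(CC)CC | intermediate
12 | ethyl 1-propenyl ether | CCOC=CC | starting material
13 | macrocyclic bromoacetal (acetal and C–Br carbons mixed) | CCOC(C(C)Br)O[C@@H]1C/C=C/C[C@]2(C)O[C@H]2CC/C(C)=C/CC[C@]1(C)O[Si](CC)(CC)CC | intermediate
14 | bicyclic ethyl acetal (6R; C2, C3 mixed) | CC1C(OCC)O[C@@H]2C[C@H]1CC[C@]1(C)O[C@H]1CC/C(C)=C/CC[C@]2(C)O[Si](CC)(CC)CC | intermediate
15 | lactol (C2, C3 mixed) | CC1C(O)O[C@@H]2C[C@H]1CC[C@]1(C)O[C@H]1CC/C(C)=C/CC[C@]2(C)O[Si](CC)(CC)CC | intermediate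
16 | δ-lactone (C2 epimers) | CC1C(=O)O[C@@H]2C[C@H]1CC[C@]1(C)O[C@H]1CC/C(C)=C/CC[C@]2(C)O[Si](CC)(CC)CC | intermediate
17 | (2S)-lactone, 17-O-triethylsilyl ether | C[C@@H]1C(=O)O[C@@H]2C[C@H]1CC[C@]1(C)O[C@H]1CC/C(C)=C/CC[C@]2(C)O[Si](CC)(CC)CC | intermediate
18 | (2S)-hydroxy lactone | C[C@@H]1C(=O)O[C@@H]2C[C@H]1CC[C@]1(C)O[C@H]1CC/C(C)=C/CC[C@]2(C)O | intermediate
19 | CNP0297487.4 (2S,4R,6R,9S,10S,13S,14E,17S) | C[C@@H]1C(=O)O[C@@H]2C[C@H]1CC[C@]1(C)O[C@H]1CC[C@](C)(OO)/C=C/C[C@]2(C)O | target

Total steps: 16. Longest linear sequence: 16 steps (1 to 19).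

**Steps most likely to fail**

Step 16. The perepoxide on C13=C14 may take its hydrogen from the C13 methyl group, the other cis-disposed allylic position, instead of from C15, or oxygen may enter on the face that leads to the 13R epimer. The fallback is a regio-correcting loop that sets out from 18 and comes back to 18. The mis-oxygenated product of the photooxygenation, the 14-hydroperoxide with an exocyclic C13 methylene group F1, is separated and reduced with PPh3 to the allylic alcohol F2. A Mitsunobu reaction with o-nitrobenzenesulfonylhydrazine (PPh3, diethyl azodicarboxylate, THF, −30 °C) gives the allylic sulfonylhydrazine F3. On warming, F3 loses o-nitrobenzenesulfinic acid to give the allylic diazene F4, which expels N2 with transfer of hydrogen to the exocyclic carbon; this restores the C13 methyl group and the C13=C14 alkene of 18, which re-enters step 16. The loop corrects regiochemistry only; a 13R epimer cannot be returned this way.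

Step 8. Substitution at C8, a primary carbon next to the fully substituted epoxide carbon C9, may be slower than decomposition of the triflate or bromohydrin formation by magnesium bromide. The fallback sets out from 9 and comes back at 10, and gives the hindered substitution to a small sp nucleophile. Lithium (trimethylsilyl)acetylide in THF/DMPU at −78 °C should displace the triflate and leave both oxiranes, giving the silylalkyne F5. K2CO3 in MeOH removes the silyl group to give the terminal alkyne F6. Lindlar semi-hydrogenation (H2, Pd on CaCO3 poisoned with Pb(OAc)2, quinoline) gives the C7 vinyl epoxide F7. The copper-catalysed vinyl Grignard reaction of step 8 then only has to open the terminal oxirane, which gives 10.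

Step 11. The C2 radical may be reduced by Bu3SnH before the comparatively slow 6-exo closure, returning the uncyclised acetal. The fallback sets out from 11 and comes back at 14, and closes the ring by iodine atom transfer with no hydride donor present. N-Iodosuccinimide and 12 convert 11 into the iodoacetal F8. Hexabutylditin (Bu3Sn)2 (cat.) under sunlamp irradiation in benzene at 80 °C should carry the chain, in which the open radical can only cyclise or return to F8 and the cyclised C7 radical takes iodine to give the C7 iodide F9. Bu3SnH with AIBN then removes the iodine and gives 14.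

**Further compounds**

F1 | step 16 | 14-hydroperoxide with exocyclic C13 methylene (regioisomer of 19) | C[C@@H]1C(=O)O[C@@H]2C[C@H]1CC[C@]1(C)O[C@H]1CCC(=C)C(OO)CC[C@]2(C)O
F2 | step 16 | C14 allylic alcohol with exocyclic C13 methylene | C[C@@H]1C(=O)O[C@@H]2C[C@H]1CC[C@]1(C)O[C@H]1CCC(=C)C(O)CC[C@]2(C)O
F3 | step 16 | C14 N-(2-nitrophenylsulfonyl)hydrazine | C[C@@H]1C(=O)O[C@@H]2C[C@H]1CC[C@]1(C)O[C@H]1CCC(=C)C(N(N)S(=O)(=O)c3ccccc3[N+](=O)[O-])CC[C@]2(C)O
F4 | step 16 | C14 allylic diazene | C[C@@H]1C(=O)O[C@@H]2C[C@H]1CC[C@]1(C)O[C@H]1CCC(=C)C(N=N)CC[C@]2(C)O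
F5 | step 8 | C8 (trimethylsilyl)ethynyl bis-epoxide | C[Si](C)(C)C#CC[C@]1(C)O[C@H]1CC/C(C)=C/CC[C@](C)(O[Si](CC)(CC)CC)[C@H]2CO2
F6 | step 8 | C8 ethynyl bis-epoxide | C#CC[C@]1(C)O[C@H]1CC/C(C)=C/CC[C@](C)(O[Si](CC)(CC)CC)[C@H]2CO2
F7 | step 8 | C8 vinyl bis-epoxide | C=CC[C@]1(C)O[C@H]1CC/C(C)=C/CC[C@](C)(O[Si](CC)(CC)CC)[C@H]2CO2
F8 | step 11 | macrocyclic iodoacetal | CCOC(C(C)I)O[C@@H]1C/C=C/C[C@]2(C)O[C@H]2CC/C(C)=C/CC[C@]1(C)O[Si](CC)(CC)CC
F9 | step 11 | bicyclic ethyl acetal with iodine on C7 | CC1C(OCC)O[C@@H]2C[C@H]1C(I)C[C@]1(C)O[C@H]1CC/C(C)=C/CC[C@]2(C)O[Si](CC)(CC)CC
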